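The route disconnects the tetrasubstituted C5=C6 double bond of the cyclohexene (ring A; benzofuranone numbering, C6 bearing the acyloxymethyl group and C5 the side chain). Because C5 and C6 carry no hydrogen, each can enter as a terminal methylidene. Ring-closing metathesis of an acyclic 1,7-diene built from two 1,1-disubstituted alkenes forms this bond and closes ring A in one operation, with all four stereocentres already set and the α-methylene lactone (ring B) untouched. The precursor is a trans-4,5-disubstituted α-methylene-γ-butyrolactone bearing a 2-(chloromethyl)allyl arm and a hydroxylated 2-methylidene arm, assembled from an (R)-butenolide allylstannane and an (S)-citronellal-derived enal. The allylic chloride later receives the methacrylate.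

Key step: step 12

Remark: the target is read from its SMILES as (3aR,4S,7aR) with an (S) side-chain centre, i.e. a trans-fused lactone with the C4 hydroxyl cis to the C3a–C3 bond; compounds 1, 3, 5, 10 and 19 are taken as commercial.

Step 1
Reactants: 1 3-chloro-2-(chloromethyl)prop-1-ene
Product: 2 tributyl[2-(chloromethyl)prop-2-en-1-yl]stannane
Conditions: Bu3SnH, LiN(iPr)2, THF, 0 °C; then 1 (3 equiv), THF, −78 °C
Reagents that add atoms: tributyltin hydride CCCC[SnH](CCCC)CCCC
Why: Stannyl anion alkylation, in which Bu3SnLi displaces one chloride of the symmetrical bis-allylic dichloride (SN2 and SN2' paths give the same product) and the excess of 1 suppresses double substitution.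

Step 2
Reactants: 3 (E)-but-2-enal; 2 tributyl[2-(chloromethyl)prop-2-en-1-yl]stannane
Product: 4 (4R,5E)-2-(chloromethyl)hepta-1,5-dien-4-ol
Conditions: (R)-BINOL (20 mol %), Ti(OiPr)4 (10 mol %), 4 Å MS, CH2Cl2, −20 °C; aq NaHCO3
Reagents that add atoms: none
Why: Keck asymmetric allylation, in which the BINOL–Ti(OiPr)4 Lewis acid activates the enal for 1,2-addition of the 2-substituted allylstannane and (R)-BINOL should direct Re-face attack, setting the carbinol (later C7a) as R.

Step 3
Reactants: 4 (4R,5E)-2-(chloromethyl)hepta-1,5-dien-4-ol; 5 2-(bromomethyl)prop-2-enoic acid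
Product: 6 (4R,5E)-2-(chloromethyl)hepta-1,5-dien-4-yl 2-(bromomethyl)prop-2-enoate
Conditions: DCC, DMAP (5 mol %), CH2Cl2, 0 °C
Reagents that add atoms: none
Why: Steglich esterification, which acylates the secondary allylic alcohol with retention of configuration, the low DMAP loading and low temperature limiting attack on the allylic bromide.

Step 4
Reactants: 6 (4R,5E)-2-(chloromethyl)hepta-1,5-dien-4-yl 2-(bromomethyl)prop-2-enoate
Product: 7 (5R)-3-(bromomethyl)-5-[2-(chloromethyl)prop-2-en-1-yl]furan-2(5H)-one
Conditions: second-generation Grubbs catalyst (5 mol %), CH2Cl2 (0.01 M), 40 °C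
Reagents that add atoms: none
Why: Ring-closing metathesis, in which the ruthenium carbene loads on the propenyl group and closes onto the acrylate alkene to give the butenolide with loss of propene, the alternative closure onto the chloromethallyl alkene being a slower tetrasubstituted six-ring closure and the C5 stereocentre being untouched.

Step 5
Reactants: 7 (5R)-3-(bromomethyl)-5-[2-(chloromethyl)prop-2-en-1-yl]furan-2(5H)-one
Product: 9 (5R)-5-[2-(chloromethyl)prop-2-en-1-yl]-3-[(tributylstannyl)methyl]furan-2(5H)-one, via allylzinc bromide 8 (not isolated)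
Conditions: Zn dust, Bu3SnCl, THF, 0 to 20 °C (7 added slowly)
Reagents that add atoms: tributyltin chloride CCCC[Sn](Cl)(CCCC)CCCC
Why: Barbier-type allylzinc formation and transmetallation to tin, in which zinc should insert into the carbonyl-activated allylic C–Br bond far faster than into the isolated allylic chloride and Bu3SnCl traps the allylzinc at its primary terminus to give the conjugated allylstannane.

Step 6
Reactants: 10 (S)-citronellal
Product: 11 (6S)-8,8-dimethoxy-2,6-dimethyloct-2-ene
Conditions: HC(OMe)3, MeOH, PPTS (2 mol %), 20 °C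
Reagents that add atoms: trimethyl orthoformate COC(OC)OC; methanol CO
Why: Acid-catalysed acetalisation driven by the orthoformate masks the aldehyde under conditions mild enough to avoid the carbonyl-ene cyclisation of citronellal, the remote stereocentre being untouched.

Step 7
Reactants: 11 (6S)-8,8-dimethoxy-2,6-dimethyloct-2-ene
Product: 13 (4S)-6,6-dimethoxy-4-methylhexan-1-ol, via ozonolysis aldehyde 12 (not isolated)
Conditions: O3, CH2Cl2/MeOH 4:1, −78 °C; then NaBH4, −78 to 0 °C
Reagents that add atoms: ozone [O-][O+]=O
Why: Ozonolysis with reductive work-up, in which ozone cleaves the only alkene and borohydride reduces the ozonolysis products directly to the primary alcohol, the acetal being inert to both.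

Step 8
Reactants: 13 (4S)-6,6-dimethoxy-4-methylhexan-1-ol
Product: 14 (4S)-6,6-dimethoxy-4-methylhexyl acetate
Conditions: Ac2O, pyridine, DMAP (cat), CH2Cl2, 20 °C
Reagents that add atoms: acetic anhydride CC(=O)OC(C)=O
Why: DMAP-catalysed acylation of the primary alcohol installs the side-chain acetate of the target at a stage where no other hydroxyl is present.

Step 9
Reactants: 14 (4S)-6,6-dimethoxy-4-methylhexyl acetate
Product: 15 (4S)-4-methyl-6-oxohexyl acetate
Conditions: Amberlyst-15, acetone/H2O 10:1, 20 °C
Reagents that add atoms: water O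
Why: Acetal hydrolysis under mild aqueous acid frees the aldehyde without cleaving the primary acetate, and the stereocentre β to the aldehyde cannot epimerise.

Step 10
Reactants: 15 (4S)-4-methyl-6-oxohexyl acetate
Product: 16 (4S)-5-formyl-4-methylhex-5-en-1-yl acetate
Conditions: aq HCHO (37%), pyrrolidine (10 mol %), propionic acid (10 mol %), i-PrOH, 45 °C
Reagents that add atoms: formaldehyde C=O
Why: Organocatalytic α-methylenation (Mannich condensation with formaldehyde, then elimination of the amine) converts the α-CH2 into the 2-substituted acrolein, and the stereocentre, being β to the carbonyl and outside the enamine, should be retained.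

Step 11
Reactants: 9 (5R)-5-[2-(chloromethyl)prop-2-en-1-yl]-3-[(tributylstannyl)methyl]furan-2(5H)-one; 16 (4S)-5-formyl-4-methylhex-5-en-1-yl acetate
Product: 17 (4S,6S)-6-[(2R,3R)-2-[2-(chloromethyl)prop-2-en-1-yl]-4-methylidene-5-oxooxolan-3-yl]-6-hydroxy-4-methyl-5-methylidenehexyl acetate
Conditions: BF3·OEt2 (1.2 equiv), CH2Cl2, −78 °C; aq NaHCO3
Reagents that add atoms: none
Why: Lewis acid-promoted SE2' addition of a 2-carbonyl-substituted allylstannane to an aldehyde, in which the BF3-bound enal is attacked by the butenolide β-carbon anti to the C5 substituent (setting the trans lactone, oxolane C3 as R) through an open antiperiplanar transition state with the aldehyde substituent over the ring C–H and away from C5, which should give the syn carbinol (6S) where a closed chair would give its epimer.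

Step 12
Reactants: 17 (4S,6S)-6-[(2R,3R)-2-[2-(chloromethyl)prop-2-en-1-yl]-4-methylidene-5-oxooxolan-3-yl]-6-hydroxy-4-methyl-5-methylidenehexyl acetate
Product: 18 (4S)-4-[(3aR,4S,7aR)-6-(chloromethyl)-4-hydroxy-3-methylidene-2-oxo-2,3,3a,4,7,7a-hexahydro-1-benzofuran-5-yl]pentyl acetate
Conditions: RuCl2(=CH-C6H4-2-OiPr)(1,3-di-o-tolylimidazolidin-2-ylidene) (o-tolyl second-generation Hoveyda-Grubbs catalyst, 10 mol % in portions), 1,4-benzoquinone (20 mol %), toluene (0.005 M), 80 °C, argon sparge
Reagents that add atoms: none
Why: The ruthenium alkylidene should exchange onto the less hindered chloromethallyl methylidene (future C6), add intramolecularly by [2+2] cycloaddition to the methylidene on future C5, and expel ethylene by cycloreversion to leave the C5=C6 double bond. The closest known reaction type is ring-closing olefin metathesis of dienes with two 1,1-disubstituted alkenes to tetrasubstituted cycloalkenes, for which the small N-aryl carbene ligand of this catalyst is suited. Ring A is closed by joining the two internal alkene carbons of a 1,7-diene, so the six ring atoms C5, C4, C3a, C7a, C7 and C6 all come from the chain and the two terminal CH2 groups leave. No new stereocentre is formed, and the four existing ones (C4, C3a, C7a and the side-chain carbon) are sp3 centres outside the metallacycle that cannot epimerise under these neutral conditions. The step needs site selectivity among three 1,1-disubstituted alkenes, which the substrate secures because closure onto the electron-poor α-methylene lactone would give a cyclobutene or a bridgehead alkene; the trans lactone holds the two arms gauche, the free allylic hydroxyl should assist closure, and high dilution with ethylene removal suppresses cross-metathesis.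

Step 13
Reactants: 18 (4S)-4-[(3aR,4S,7aR)-6-(chloromethyl)-4-hydroxy-3-methylidene-2-oxo-2,3,3a,4,7,7a-hexahydro-1-benzofuran-5-yl]pentyl acetate; 19 sodium methacrylate
Product: 20 [(3aR,4S,7aR)-5-[(2S)-5-acetoxypentan-2-yl]-4-hydroxy-3-methylidene-2-oxo-2,3,3a,4,7,7a-hexahydro-1-benzofuran-6-yl]methyl 2-methylprop-2-enoate (target)
Conditions: Bu4NI (10 mol %), BHT (cat), DMF, 40 °C
Reagents that add atoms: none
Why: Carboxylate O-alkylation, in which the weakly basic methacrylate displaces the primary allylic chloride by SN2 under iodide catalysis, so the free C4 hydroxyl is neither acylated nor deprotonated and the lactone and acetate stay intact.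

Compound list
1 | 3-chloro-2-(chloromethyl)prop-1-ene | C=C(CCl)CCl | starting material
2 | tributyl[2-(chloromethyl)prop-2-en-1-yl]stannane | C=C(CCl)C[Sn](CCCC)(CCCC)CCCC | intermediate
3 | (E)-but-2-enal (crotonaldehyde) | C/C=C/C=O | starting material
4 | (4R,5E)-2-(chloromethyl)hepta-1,5-dien-4-ol | C/C=C/[C@H](O)CC(=C)CCl | intermediate
5 | 2-(bromomethyl)prop-2-enoic acid | OC(=O)C(=C)CBr | starting material
6 | (4R,5E)-2-(chloromethyl)hepta-1,5-dien-4-yl 2-(bromomethyl)prop-2-enoate | C/C=C/[C@H](OC(=O)C(=C)CBr)CC(=C)CCl | intermediate
7 | (5R)-3-(bromomethyl)-5-[2-(chloromethyl)prop-2-en-1-yl]furan-2(5H)-one | ClCC(=C)C[C@H]1OC(=O)C(CBr)=C1 | intermediate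
8 | allylzinc bromide derived from 7 (not isolated) | ClCC(=C)C[C@H]1OC(=O)C(C[Zn]Br)=C1 | intermediate
9 | (5R)-5-[2-(chloromethyl)prop-2-en-1-yl]-3-[(tributylstannyl)methyl]furan-2(5H)-one | ClCC(=C)C[C@H]1OC(=O)C(C[Sn](CCCC)(CCCC)CCCC)=C1 | intermediate
10 | (S)-citronellal, (3S)-3,7-dimethyloct-6-enal | O=CC[C@@H](C)CCC=C(C)C | starting material
11 | (6S)-8,8-dimethoxy-2,6-dimethyloct-2-ene | COC(OC)C[C@@H](C)CCC=C(C)C | intermediate
12 | (4S)-6,6-dimethoxy-4-methylhexanal (ozonolysis aldehyde, not isolated) | COC(OC)C[C@@H](C)CCC=O | intermediate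
13 | (4S)-6,6-dimethoxy-4-methylhexan-1-ol | COC(OC)C[C@@H](C)CCCO | intermediate
14 | (4S)-6,6-dimethoxy-4-methylhexyl acetate | COC(OC)C[C@@H](C)CCCOC(C)=O | intermediate
15 | (4S)-4-methyl-6-oxohexyl acetate | O=CC[C@@H](C)CCCOC(C)=O | intermediate
16 | (4S)-5-formyl-4-methylhex-5-en-1-yl acetate | O=CC(=C)[C@@H](C)CCCOC(C)=O | intermediate
17 | (4S,6S)-6-[(2R,3R)-2-[2-(chloromethyl)prop-2-en-1-yl]-4-methylidene-5-oxooxolan-3-yl]-6-hydroxy-4-methyl-5-methylidenehexyl acetate | ClCC(=C)C[C@H]1OC(=O)C(=C)[C@@H]1[C@H](O)C(=C)[C@@H](C)CCCOC(C)=O | intermediate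
18 | (4S)-4-[(3aR,4S,7aR)-6-(chloromethyl)-4-hydroxy-3-methylidene-2-oxo-2,3,3a,4,7,7a-hexahydro-1-benzofuran-5-yl]pentyl acetate | ClCC1=C([C@@H](C)CCCOC(C)=O)[C@@H](O)[C@H]2C(=C)C(=O)O[C@@H]2C1 | intermediate
19 | sodium methacrylate | C=C(C)C(=O)[O-].[Na+] | starting material
20 | [(3aR,4S,7aR)-5-[(2S)-5-acetoxypentan-2-yl]-4-hydroxy-3-methylidene-2-oxo-2,3,3a,4,7,7a-hexahydro-1-benzofuran-6-yl]methyl 2-methylprop-2-enoate | C=C(C)C(=O)OCC1=C([C@@H](C)CCCOC(C)=O)[C@@H](O)[C@H]2C(=C)C(=O)O[C@@H]2C1 | target

Total step count: 13.
Longest linear sequence: 8 steps (steps 1, 2, 3, 4, 5, 11, 12, 13; the citronellal branch, steps 6 to 10 followed by 11 to 13, is equally long).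

Steps most likely to fail

Step 12 (ring-closing metathesis). The ruthenium alkylidene may load on the chloromethallyl terminus but fail to engage the doubly α-branched C5 methylidene, so that catalyst decomposition and intermolecular cross-metathesis take over. The fallback sets out from 17 and comes back at 18, closing the same C5=C6 bond by carbonyl olefination instead of olefin–olefin metathesis. Hydroxyl-directed epoxidation of the allylic-alcohol methylidene of 17 (VO(acac)2, t-BuOOH, CH2Cl2) should give the epoxy alcohol F1, and silylation (TBSCl, imidazole, DMF) the silyl ether F2. H5IO6 in THF/H2O would cleave the terminal epoxide to the ketone F3 with loss of formaldehyde. One equivalent of Mo(=CHCMe2Ph)(=N-2,6-iPr2C6H3)[OCMe(CF3)2]2 (benzene, 25 °C) should then exchange onto the chloromethallyl alkene and olefinate the ketone intramolecularly (alkylidene-mediated olefin metathesis followed by carbonyl olefination) to give the cyclised silyl ether F4. HF·pyridine would return 18.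

Step 11 (allylstannane addition). The syn preference at the new carbinol may erode through a competing synclinal or closed arrangement, or the electron-poor stannane may react too slowly and be lost by protodestannylation. The fallback sets out from 7 and 16 and comes back at 17. Barbier allylation of 16 with bromide 7 and Zn (THF/sat aq NH4Cl, 0 °C), through allylzinc 8 and a closed chair transition state, should give the trans lactone but mainly the C6-epimeric carbinol F5. Oxidation with Dess–Martin periodinane would give the enone F6. Luche reduction (NaBH4, CeCl3·7H2O, MeOH, −78 °C) under Felkin–Anh control, with hydride anti to the oxolane C3–C2 bond, should then deliver the (6S)-alcohol 17; the facial preference in this reduction is itself uncertain.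

Step 5 (zinc-mediated stannylation). The allylzinc may be protonated or undergo Wurtz-type homocoupling before the tin chloride traps it, and zinc may also begin to insert into the allylic chloride. The fallback sets out from 4 and comes back at 9, bringing tin in before the butenolide is formed so that no organozinc is needed. 2-[(Tributylstannyl)methyl]prop-2-enoic acid F7, obtained by LiOH saponification of commercial ethyl 2-[(tributylstannyl)methyl]acrylate, would be coupled to 4 (DCC, DMAP, CH2Cl2, 0 °C) to give the stannyl ester F8. Ring-closing metathesis of F8 (second-generation Grubbs catalyst, CH2Cl2, 40 °C) should give 9 directly with loss of propene.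

Further compounds
F1 | step 12 | epoxy alcohol from 17, oxirane on the allylic-alcohol methylidene (both epimers at the oxirane carbon) | ClCC(=C)C[C@H]1OC(=O)C(=C)[C@@H]1[C@H](O)C2(CO2)[C@@H](C)CCCOC(C)=O
F2 | step 12 | tert-butyldimethylsilyl ether of F1 | ClCC(=C)C[C@H]1OC(=O)C(=C)[C@@H]1[C@H](O[Si](C)(C)C(C)(C)C)C2(CO2)[C@@H](C)CCCOC(C)=O
F3 | step 12 | α-silyloxy ketone from cleavage of the epoxide of F2 | ClCC(=C)C[C@H]1OC(=O)C(=C)[C@@H]1[C@H](O[Si](C)(C)C(C)(C)C)C(=O)[C@@H](C)CCCOC(C)=O
F4 | step 12 | tert-butyldimethylsilyl ether of 18 | ClCC1=C([C@@H](C)CCCOC(C)=O)[C@@H](O[Si](C)(C)C(C)(C)C)[C@H]2C(=C)C(=O)O[C@@H]2C1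
F5 | step 11 | (6R)-epimer of 17 | ClCC(=C)C[C@H]1OC(=O)C(=C)[C@@H]1[C@@H](O)C(=C)[C@@H](C)CCCOC(C)=O
F6 | step 11 | enone from oxidation of F5 | ClCC(=C)C[C@H]1OC(=O)C(=C)[C@@H]1C(=O)C(=C)[C@@H](C)CCCOC(C)=O
F7 | step 5 | 2-[(tributylstannyl)methyl]prop-2-enoic acid | OC(=O)C(=C)C[Sn](CCCC)(CCCC)CCCC
F8 | step 5 | (4R,5E)-2-(chloromethyl)hepta-1,5-dien-4-yl 2-[(tributylstannyl)methyl]prop-2-enoate | C/C=C/[C@H](OC(=O)C(=C)C[Sn](CCCC)(CCCC)CCCC)CC(=C)CCl
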